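**Strategy.** Ring B is disconnected across C7–C8 and C9–C10. Its tetrasubstituted C8=C9 alkene lies next to quaternary C10 and faces an oxygen at C6, which is the pattern left by a cycloaddition of an alkyne with a 2-oxygenated diene built on ring A. One copper-catalysed [4+2] reaction joins a β-cyclocitral-derived 2-silyloxydiene (C10=C5–C6=C7) to a but-2-ynoyl oxazolidinone (C8≡C9). It closes ring B, sets C10, and leaves the C6 ketone masked as a silyl enol ether and C11 as an acyl group. The acyl group is then extended to the (Z)-side chain by B-alkyl Suzuki coupling, and the masked ketone is converted into the trans 6β-acetoxy-7α-hydroxy pair.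

Key step: step 5

Remark on numbering: positions are given in labdane numbering (ring A: C1–C5 and C10; ring B: C5–C10; C17 on C8, C18 and C19 on C4, C20 on C10, side chain C11–C16 on C9). Drimane-type intermediates use the same locants.

Assumption: the sense of induction at C10 in step 5 is set by the ligand, whose two antipodes are equally available. The route is written for the one that gives the (10S) adduct.

Step 1
Reactants: 1 β-cyclocitral (2,6,6-trimethylcyclohex-1-ene-1-carbaldehyde)
Product: 2 1-(2,6,6-trimethylcyclohex-1-en-1-yl)ethan-1-ol (racemic)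
Conditions: MeMgBr, THF, 0 °C → rt; aq NH4Cl
Reagents that add atoms: methylmagnesium bromide, C[Mg]Br
Why: Grignard 1,2-addition to this hindered enal is standard, and the racemic carbinol centre is erased in step 2.

Step 2
Reactants: 2 1-(2,6,6-trimethylcyclohex-1-en-1-yl)ethan-1-ol
Product: 3 1-(2,6,6-trimethylcyclohex-1-en-1-yl)ethan-1-one
Conditions: DMP (1,1,1-triacetoxy-1,2-benziodoxol-3-one), CH2Cl2, rt
Reagents that add atoms: none
Why: Dess–Martin oxidation of the secondary allylic alcohol gives the twisted methyl ketone without touching the tetrasubstituted alkene.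

Step 3
Reactants: 3 1-(2,6,6-trimethylcyclohex-1-en-1-yl)ethan-1-one
Product: 4 2-[1-(tert-butyldimethylsilyloxy)vinyl]-1,3,3-trimethylcyclohexene
Conditions: TBSOTf, Et3N, CH2Cl2, 0 °C
Reagents that add atoms: tert-butyldimethylsilyl trifluoromethanesulfonate, CC(C)(C)[Si](C)(C)OS(=O)(=O)C(F)(F)F
Why: Soft enolisation (silyl triflate and amine) removes a proton from the acetyl CH3, the only α-position, so the cross-conjugated 2-silyloxydiene forms and no stereocentre is created.

Step 4
Reactants: 5 but-2-ynoic acid; 6 oxazolidin-2-one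
Product: 9 3-(but-2-ynoyl)oxazolidin-2-one, via but-2-ynoic pivalic anhydride 7 (not isolated), via lithium 2-oxooxazolidin-3-ide 8 (not isolated)
Conditions: 5, PivCl, Et3N, THF, −20 °C; then 6/n-BuLi (THF, −78 °C), −78 → 0 °C
Reagents that add atoms: none
Why: Mixed-anhydride N-acylation of the lithiated oxazolidinone occurs at the less hindered ynoyl carbonyl, and the low temperature avoids base-induced isomerisation of the ynoyl group to an allenoyl group.

Step 5
Reactants: 4 2-[1-(tert-butyldimethylsilyloxy)vinyl]-1,3,3-trimethylcyclohexene (1.5 equiv); 9 3-(but-2-ynoyl)oxazolidin-2-one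
Product: 10 3-[(10S)-6-(tert-butyldimethylsilyloxy)drima-5,8-dien-11-oyl]oxazolidin-2-one (10β-methyl)
Conditions: Cu(OTf)2 (10 mol %), t-Bu-box [2,2′-(propane-2,2-diyl)bis(4-tert-butyl-4,5-dihydrooxazole)] (11 mol %, the enantiomer that delivers the (10S) adduct), 4 Å MS, CH2Cl2, −20 °C → rt
Reagents that add atoms: none
Why: Proposed new method: the square-planar divalent copper complex chelates both carbonyl groups of 9 and activates the alkyne π bond conjugated with the acyl group, so that the nucleophilic CH2 terminus C7 of the silyl enol ether bonds to the β-carbon C8 and the copper-bound allenolate carbon C9 then bonds to C10, in one asynchronous [4+2] event or, at the stepwise limit, as a Mukaiyama–Michael addition followed by ring closure, both leading to 10. The closest known reactions are the Cu(OTf)2–bis(oxazoline)-catalysed Diels–Alder reactions of 3-acryloyl- and 3-crotonoyl-oxazolidin-2-ones and the thermal cycloadditions of 2,6,6-trimethyl-1-vinylcyclohexene-type dienes with acetylenic esters; an alkynoyl imide on this tetrasubstituted diene has not been shown. Ring B closes as the six-membered ring of an intermolecular [4+2] cycloaddition (at the stepwise limit a six-membered closure of C9 onto the silyloxyallyl cation terminus C10), and the alkyne leaves the C8=C9 alkene with C17 and C11 already in place. The one new stereocentre, quaternary C10, is controlled by the tert-butyl groups of the C2-symmetric ligand, which close two diagonal quadrants around the chelate and so dictate on which side ring A and the silyloxy group of the incoming diene can lie. The step needs regioselectivity, secured in the substrate by the 2-silyloxy group (C7 is the nucleophilic terminus, the methyl-bearing C8 the electrophilic β-carbon), and enantioselectivity, which rests on the catalyst alone; the robust tert-butyldimethylsilyl group is kept so that the enol ether survives the Lewis acid and stores the C6 ketone. The choice of ligand enantiomer for the 10β-methyl adduct is covered by the assumption before the steps.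

Step 6
Reactants: 10 3-[(10S)-6-(tert-butyldimethylsilyloxy)drima-5,8-dien-11-oyl]oxazolidin-2-one
Product: 11 6-(tert-butyldimethylsilyloxy)drima-5,8-dien-11-ol (10β-methyl)
Conditions: LiBH4, MeOH (1.5 equiv), THF, 0 °C
Reagents that add atoms: none
Why: Reductive cleavage of an N-acyl oxazolidinone with lithium borohydride (lithium chelation activates the exocyclic carbonyl) gives the primary alcohol, while the silyl enol ether and the tetrasubstituted alkene are inert and C10 is untouched.

Step 7
Reactants: 11 6-(tert-butyldimethylsilyloxy)drima-5,8-dien-11-ol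
Product: 12 6-(tert-butyldimethylsilyloxy)drima-5,8-dien-11-al
Conditions: DMP, pyridine, CH2Cl2, 0 °C
Reagents that add atoms: none
Why: Buffered Dess–Martin oxidation converts the primary allylic alcohol into the β-cyclocitral-like enal under non-acidic conditions that spare the silyl enol ether.

Step 8
Reactants: 12 6-(tert-butyldimethylsilyloxy)drima-5,8-dien-11-al
Product: 13 6-(tert-butyldimethylsilyloxy)-13,14,15,16-tetranorlabda-5,8,11-triene (C9 bears CH=CH2)
Conditions: Ph3PCH3Br, KOt-Bu, THF, 0 °C → rt
Reagents that add atoms: methyltriphenylphosphonium bromide, C[P+](c1ccccc1)(c1ccccc1)c1ccccc1.[Br-]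
Why: Wittig methylenation is reliable on hindered enals of the β-cyclocitral type that lack α-hydrogens, and it turns C11 into the vinyl group C11=C12 needed for hydroboration.

Step 9
Reactants: 14 but-2-yn-1-ol
Product: 16 (Z)-3-iodobut-2-en-1-ol, via sodium cyclic vinylalanate 15 (not isolated)
Conditions: NaAlH2(OCH2CH2OMe)2, THF, 0 °C → rt; then I2, −78 → 0 °C
Reagents that add atoms: iodine, II
Why: The propargylic alkoxide directs trans-hydroalumination (hydride to C2, aluminium to C3 in a five-membered alanate), and iodinolysis with retention gives the vinyl iodide with iodine and CH2OH cis, which fixes the later 13Z geometry.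

Step 10
Reactants: 16 (Z)-3-iodobut-2-en-1-ol
Product: 17 (Z)-tert-butyl[(3-iodobut-2-en-1-yl)oxy]diphenylsilane
Conditions: TBDPSCl, imidazole, CH2Cl2, rt
Reagents that add atoms: tert-butyldiphenylsilyl chloride, CC(C)(C)[Si](Cl)(c1ccccc1)c1ccccc1
Why: This is a standard silylation of a primary alcohol, and the tert-butyldiphenylsilyl ether is chosen because it survives the buffered fluoride of step 12 and the strong base of step 13.

Step 11
Reactants: 13 6-(tert-butyldimethylsilyloxy)-13,14,15,16-tetranorlabda-5,8,11-triene; 17 (Z)-tert-butyl[(3-iodobut-2-en-1-yl)oxy]diphenylsilane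
Product: 19 (13Z)-6-(tert-butyldimethylsilyloxy)-15-(tert-butyldiphenylsilyloxy)labda-5,8,13-triene, via C12 alkyl-9-BBN borane 18 (not isolated)
Conditions: 9-BBN, THF, 0 °C → rt; then 17, Pd(dppf)Cl2 (5 mol %), AsPh3, aq K3PO4, DMF, rt
Reagents that add atoms: none
Why: 9-BBN adds anti-Markovnikov to the only unhindered alkene (the vinyl group, boron at C12), and the B-alkyl borane undergoes Suzuki–Miyaura coupling with the vinyl iodide with retention of geometry, forming C12–C13 and the 13Z alkene.

Step 12
Reactants: 19 (13Z)-6-(tert-butyldimethylsilyloxy)-15-(tert-butyldiphenylsilyloxy)labda-5,8,13-triene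
Product: 20 (13Z)-15-(tert-butyldiphenylsilyloxy)labda-8,13-dien-6-one (5α-H, trans ring fusion)
Conditions: Bu4NF, AcOH (1:1), THF, −20 → 0 °C
Reagents that add atoms: none
Why: Fluoride cleaves the silyl enol ether much faster than the primary tert-butyldiphenylsilyl ether, and acetic acid protonates the enolate at C5 from the α face, anti to the axial C10 methyl, giving the trans fusion (also the more stable one) while the buffer keeps C8=C9 from moving into conjugation.

Step 13
Reactants: 20 (13Z)-15-(tert-butyldiphenylsilyloxy)labda-8,13-dien-6-one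
Product: 22 (13Z)-15-(tert-butyldiphenylsilyloxy)-7α-hydroxylabda-8,13-dien-6-one, via potassium 6,8-dienolate 21 (not isolated)
Conditions: KN(SiMe3)2, THF, −78 °C; 2-(phenylsulfonyl)-3-phenyloxaziridine, −78 °C; AcOH
Reagents that add atoms: 2-(phenylsulfonyl)-3-phenyloxaziridine, O=S(=O)(c1ccccc1)N1OC1c1ccccc1
Why: The base removes a C7 proton (α to the ketone and allylic, far more accessible than the tertiary C5–H), and N-sulfonyloxaziridine oxidation of the dienolate at its α-carbon occurs from the α face, which is the pseudoaxial trajectory of the ring B half-chair and the side away from the axial C10 methyl, giving the 7α-alcohol.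

Step 14
Reactants: 22 (13Z)-15-(tert-butyldiphenylsilyloxy)-7α-hydroxylabda-8,13-dien-6-one
Product: 23 (13Z)-15-(tert-butyldiphenylsilyloxy)labda-8,13-diene-6β,7α-diol
Conditions: NaBH4, MeOH/THF, −20 °C
Reagents that add atoms: none
Why: Borohydride reduction of the C6 ketone occurs from the α face because the β face is closed by the two syn-axial methyl groups on C4 and C10, giving the axial 6β-alcohol trans to the 7α-hydroxyl.

Step 15
Reactants: 23 (13Z)-15-(tert-butyldiphenylsilyloxy)labda-8,13-diene-6β,7α-diol
Product: 24 (13Z)-15-(tert-butyldiphenylsilyloxy)-7α-(triethylsilyloxy)labda-8,13-dien-6β-ol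
Conditions: Et3SiCl, imidazole, DMF, 0 °C
Reagents that add atoms: chlorotriethylsilane, CC[Si](Cl)(CC)CC
Why: Silyl ether formation selects the allylic 7α-hydroxyl because the 6β-hydroxyl is axial and flanked by two syn-axial methyl groups.

Step 16
Reactants: 24 (13Z)-15-(tert-butyldiphenylsilyloxy)-7α-(triethylsilyloxy)labda-8,13-dien-6β-ol
Product: 25 (13Z)-15-(tert-butyldiphenylsilyloxy)-7α-(triethylsilyloxy)labda-8,13-dien-6β-yl acetate
Conditions: Ac2O, DMAP, Et3N, ClCH2CH2Cl, 60 °C
Reagents that add atoms: acetic anhydride, CC(=O)OC(C)=O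
Why: DMAP-catalysed acylation with excess anhydride and heat esterifies the hindered axial 6β-alcohol, the only free hydroxyl left, and the trans-diaxial placement of O6 and O7 excludes silyl or acyl migration.

Step 17
Reactants: 25 (13Z)-15-(tert-butyldiphenylsilyloxy)-7α-(triethylsilyloxy)labda-8,13-dien-6β-yl acetate
Product: 26 (5S,6S,7S,10S,13Z)-7α,15-dihydroxylabda-8,13-dien-6β-yl acetate (target)
Conditions: HF·pyridine, pyridine, THF, 0 °C → rt
Reagents that add atoms: none
Why: Buffered hydrogen fluoride cleaves both silyl ethers (desilylation) and leaves the acetate and both alkenes untouched, and acetyl migration from O6 to O7 is disfavoured by their trans-diaxial relationship.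

**Compound list**

1 | β-cyclocitral | O=CC1=C(C)CCCC1(C)C | starting material
2 | 1-(2,6,6-trimethylcyclohex-1-en-1-yl)ethan-1-ol (racemic) | CC(O)C1=C(C)CCCC1(C)C | intermediate
3 | 1-(2,6,6-trimethylcyclohex-1-en-1-yl)ethan-1-one | CC(=O)C1=C(C)CCCC1(C)C | intermediate
4 | 2-[1-(tert-butyldimethylsilyloxy)vinyl]-1,3,3-trimethylcyclohexene | C=C(O[Si](C)(C)C(C)(C)C)C1=C(C)CCCC1(C)C | intermediate
5 | but-2-ynoic acid | CC#CC(=O)O | starting material
6 | oxazolidin-2-one | O=C1NCCO1 | starting material
7 | but-2-ynoic pivalic anhydride | CC#CC(=O)OC(=O)C(C)(C)C | intermediate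
8 | lithium 2-oxooxazolidin-3-ide | [Li+].O=C1[N-]CCO1 | intermediate
9 | 3-(but-2-ynoyl)oxazolidin-2-one | CC#CC(=O)N1CCOC1=O | intermediate
10 | 3-[(10S)-6-(tert-butyldimethylsilyloxy)drima-5,8-dien-11-oyl]oxazolidin-2-one | CC(C)(C)[Si](C)(C)OC=1CC(C)=C(C(=O)N3CCOC3=O)[C@@]2(C)CCCC(C)(C)C=12 | intermediate
11 | 6-(tert-butyldimethylsilyloxy)drima-5,8-dien-11-ol (10β-methyl) | CC(C)(C)[Si](C)(C)OC=1CC(C)=C(CO)[C@@]2(C)CCCC(C)(C)C=12 | intermediate
12 | 6-(tert-butyldimethylsilyloxy)drima-5,8-dien-11-al (10β-methyl) | CC(C)(C)[Si](C)(C)OC=1CC(C)=C(C=O)[C@@]2(C)CCCC(C)(C)C=12 | intermediate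
13 | 6-(tert-butyldimethylsilyloxy)-13,14,15,16-tetranorlabda-5,8,11-triene (10β-methyl) | CC(C)(C)[Si](C)(C)OC=1CC(C)=C(C=C)[C@@]2(C)CCCC(C)(C)C=12 | intermediate
14 | but-2-yn-1-ol | CC#CCO | starting material
15 | sodium 2,2-bis(2-methoxyethoxy)-3-methyl-2,5-dihydro-1,2-oxaluminol-2-uide (cyclic vinylalanate) | CC1=CCO[Al-]1(OCCOC)OCCOC.[Na+] | intermediate
16 | (Z)-3-iodobut-2-en-1-ol | OC/C=C(/C)I | intermediate
17 | (Z)-tert-butyl[(3-iodobut-2-en-1-yl)oxy]diphenylsilane | CC(C)(C)[Si](OC/C=C(/C)I)(c1ccccc1)c1ccccc1 | intermediate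
18 | 12-(9-borabicyclo[3.3.1]nonan-9-yl)-6-(tert-butyldimethylsilyloxy)-13,14,15,16-tetranorlabda-5,8-diene | CC(C)(C)[Si](C)(C)OC=1CC(C)=C(CCB3C4CCCC3CCC4)[C@@]2(C)CCCC(C)(C)C=12 | intermediate
19 | (13Z)-6-(tert-butyldimethylsilyloxy)-15-(tert-butyldiphenylsilyloxy)labda-5,8,13-triene | CC(C)(C)[Si](C)(C)OC=1CC(C)=C(CC/C(C)=C\CO[Si](c3ccccc3)(c4ccccc4)C(C)(C)C)[C@@]2(C)CCCC(C)(C)C=12 | intermediate
20 | (13Z)-15-(tert-butyldiphenylsilyloxy)labda-8,13-dien-6-one (5α-H) | O=C1CC(C)=C(CC/C(C)=C\CO[Si](c3ccccc3)(c4ccccc4)C(C)(C)C)[C@@]2(C)CCCC(C)(C)[C@H]12 | intermediate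
21 | potassium 6,8-dienolate of 20 | [K+].[O-]C1=CC(C)=C(CC/C(C)=C\CO[Si](c3ccccc3)(c4ccccc4)C(C)(C)C)[C@@]2(C)CCCC(C)(C)[C@H]12 | intermediate
22 | (13Z)-15-(tert-butyldiphenylsilyloxy)-7α-hydroxylabda-8,13-dien-6-one | O=C1[C@@H](O)C(C)=C(CC/C(C)=C\CO[Si](c3ccccc3)(c4ccccc4)C(C)(C)C)[C@@]2(C)CCCC(C)(C)[C@H]12 | intermediate
23 | (13Z)-15-(tert-butyldiphenylsilyloxy)labda-8,13-diene-6β,7α-diol | O[C@@H]1[C@@H](O)C(C)=C(CC/C(C)=C\CO[Si](c3ccccc3)(c4ccccc4)C(C)(C)C)[C@@]2(C)CCCC(C)(C)[C@H]12 | intermediate
24 | (13Z)-15-(tert-butyldiphenylsilyloxy)-7α-(triethylsilyloxy)labda-8,13-dien-6β-ol | O[C@@H]1[C@@H](O[Si](CC)(CC)CC)C(C)=C(CC/C(C)=C\CO[Si](c3ccccc3)(c4ccccc4)C(C)(C)C)[C@@]2(C)CCCC(C)(C)[C@H]12 | intermediate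
25 | (13Z)-15-(tert-butyldiphenylsilyloxy)-7α-(triethylsilyloxy)labda-8,13-dien-6β-yl acetate | CC(=O)O[C@@H]1[C@@H](O[Si](CC)(CC)CC)C(C)=C(CC/C(C)=C\CO[Si](c3ccccc3)(c4ccccc4)C(C)(C)C)[C@@]2(C)CCCC(C)(C)[C@H]12 | intermediate
26 | (5S,6S,7S,10S,13Z)-7α,15-dihydroxylabda-8,13-dien-6β-yl acetate | CC(=O)O[C@@H]1[C@@H](O)C(C)=C(CC/C(C)=C\CO)[C@@]2(C)CCCC(C)(C)[C@H]12 | target

**Totals.** Total step count: 17. Longest linear sequence: 14 steps (steps 1–3, 5–8 and 11–17).

**Steps most likely to fail**

Step 5. The hindered diene may stop at an open-chain conjugate adduct with loss of the silyl group instead of closing ring B. The catalyst may also discriminate poorly between the two orientations of the diene over the chelate, leaving low enantiomeric purity. The fallback uses known chemistry, sets out from diene 4 and mixed anhydride 7, and returns at alcohol 11. Commercial (S)-4-benzyloxazolidin-2-one is lithiated with n-BuLi to lithium (S)-4-benzyl-2-oxooxazolidin-3-ide F1 and acylated with 7 to (S)-4-benzyl-3-(but-2-ynoyl)oxazolidin-2-one F2. F2 and 4 are heated without catalyst (toluene, 110 °C, sealed tube), the thermal mode in which trimethylcyclohexenyl dienes and 2-silyloxydienes add to acetylenic carbonyl dienophiles. The two C10 epimers are now diastereomers. The 10β-methyl adduct, 3-[(10S)-6-(tert-butyldimethylsilyloxy)drima-5,8-dien-11-oyl]-(S)-4-benzyloxazolidin-2-one F3, is separated by chromatography from its C10 epimer F4. LiBH4/MeOH cleavage of F3 as in step 6 gives 11. Configuration then rests on a separation, not on induction, at the cost of the unwanted epimer.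

Step 6. Hydride may attack the ring carbonyl of the oxazolidinone in place of the acyl carbonyl, which is shielded by C10 and the C8 methyl, and so open the heterocycle to a hydroxyethyl amide. The fallback sets out from 10 and returns at 11. LiOH/H2O2 (THF/H2O, 0 °C), in which hydroperoxide attacks the exocyclic carbonyl even of hindered imides, gives (10S)-6-(tert-butyldimethylsilyloxy)drima-5,8-dien-11-oic acid F5 after a cold, weakly acidic work-up that spares the enol ether. LiAlH4 (Et2O, 0 °C) then reduces F5 to 11.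

Step 13. Under the basic conditions the new α-ketol may isomerise through its enediol towards the conjugated 6-hydroxy-7-ketone, the dienolate may add to the sulfonimine by-product, or oxidation may remain incomplete. The fallback sets out from 20 and returns at 24. Dienolate 21 (KN(SiMe3)2, THF, −78 °C) is trapped with Et3SiCl as the triethylsilyl 6,8-dienol ether F6. Rubottom oxidation with dimethyldioxirane (1 equiv, acetone/CH2Cl2, −78 °C) epoxidises the electron-rich C6=C7 bond from the α face, well before the isolated C13=C14 alkene reacts. The epoxide rearranges with silyl migration to (13Z)-15-(tert-butyldiphenylsilyloxy)-7α-(triethylsilyloxy)labda-8,13-dien-6-one F7, so no free α-ketol is ever exposed to base. NaBH4 reduction of F7 from the α face, as in step 14, gives 24 directly.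

**Further compounds**

F1 | step 5 | lithium (S)-4-benzyl-2-oxooxazolidin-3-ide | [Li+].O=C1[N-][C@@H](Cc2ccccc2)CO1
F2 | step 5 | (S)-4-benzyl-3-(but-2-ynoyl)oxazolidin-2-one | CC#CC(=O)N1[C@@H](Cc2ccccc2)COC1=O
F3 | step 5 | 3-[(10S)-6-(tert-butyldimethylsilyloxy)drima-5,8-dien-11-oyl]-(S)-4-benzyloxazolidin-2-one | CC(C)(C)[Si](C)(C)OC=1CC(C)=C(C(=O)N3[C@@H](Cc4ccccc4)COC3=O)[C@@]2(C)CCCC(C)(C)C=12
F4 | step 5 | C10 epimer of F3 (10α-methyl) | CC(C)(C)[Si](C)(C)OC=1CC(C)=C(C(=O)N3[C@@H](Cc4ccccc4)COC3=O)[C@]2(C)CCCC(C)(C)C=12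
F5 | step 6 | (10S)-6-(tert-butyldimethylsilyloxy)drima-5,8-dien-11-oic acid | CC(C)(C)[Si](C)(C)OC=1CC(C)=C(C(=O)O)[C@@]2(C)CCCC(C)(C)C=12
F6 | step 13 | (13Z)-15-(tert-butyldiphenylsilyloxy)-6-(triethylsilyloxy)labda-6,8,13-triene | CC[Si](CC)(CC)OC1=CC(C)=C(CC/C(C)=C\CO[Si](c3ccccc3)(c4ccccc4)C(C)(C)C)[C@@]2(C)CCCC(C)(C)[C@H]12
F7 | step 13 | (13Z)-15-(tert-butyldiphenylsilyloxy)-7α-(triethylsilyloxy)labda-8,13-dien-6-one | O=C1[C@@H](O[Si](CC)(CC)CC)C(C)=C(CC/C(C)=C\CO[Si](c3ccccc3)(c4ccccc4)C(C)(C)C)[C@@]2(C)CCCC(C)(C)[C@H]12
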